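**Retrosynthetic overview**
1. Target 23 ⇐ C-desilylation of 22 ⇐ one-pot double bromoetherification of the (7Z,9E)-diene diol 20. O13→C9 with Br→C10 closes ring C, then O4→C7 with Br→C8 closes ring B.
2. 20 ⇐ Z-selective semihydrogenation of enyne 19 ⇐ Sonogashira union (C8–C9) of ring A alkyne 11 and vinyl iodide 18.
3. 11 ⇐ 5-endo opening (O6→C3) of the Shi epoxide of E-enyne 8 ⇐ Negishi coupling ⇐ phosphoric-acid-catalysed propargylation of achiral ynal 1 (sets C6).
4. 18 ⇐ enamine-catalysed α-bromination of achiral aldehyde 15 (sets C12), then Cornforth-controlled ethyl addition (sets C13).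
5. Ring order: A (oxolane O/C3–C6), then C (oxane O/C9–C13), then B (oxolane O/C4–C7, completing the 2,5-dioxabicyclo[2.2.1]heptane).

Assumption: atoms are numbered C1–C15 along the chain from the alkyne CH (C1) to the ethyl CH3 (C15), and On is the oxygen first carried by Cn. Catalyst enantiomers are assigned from the accepted models, and the antipode is used if the sense proves opposite.

Step 1
Reactants: 1 3-(trimethylsilyl)prop-2-ynal; 2 allenylboronic acid pinacol ester
Product: 4 (3R)-1-(trimethylsilyl)hexa-1,5-diyn-3-ol, via pinacol borate ester 3 (not isolated)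
Conditions: (R)-3,3'-bis(2,4,6-triisopropylphenyl)-1,1'-binaphthyl-2,2'-diyl hydrogen phosphate (5 mol%), 4 Å MS, toluene, −20 °C; aqueous work-up
Reagents that add atoms: none
Why: Chiral-phosphoric-acid-catalysed asymmetric propargylboration (allenylboronate SE2' addition through a closed chair in which the acid binds the boronate oxygen and the formyl hydrogen) attacks one aldehyde face and sets C6 (R) as the first stereocentre of this fragment, the alkynyl group taking the place of the aryl or alkenyl group of the usual substrates.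

Step 2
Reactants: 4 (3R)-1-(trimethylsilyl)hexa-1,5-diyn-3-ol; 5 (bromoethynyl)triisopropylsilane
Product: 8 (3R,5E)-1-(trimethylsilyl)-8-(triisopropylsilyl)oct-5-ene-1,7-diyn-3-ol, via alkenylzirconocene 6 (not isolated), via alkenylzinc chloride 7 (not isolated)
Conditions: Cp2Zr(H)Cl (2.1 equiv), THF, 0 °C to rt; ZnCl2 (1.1 equiv); 5, Pd(PPh3)4 (5 mol%), rt
Reagents that add atoms: none
Why: Hydrozirconation followed by Negishi cross-coupling, in which syn Zr–H addition to the terminal alkyne (much faster than to the silyl-capped one, the first equivalent only deprotonating the OH) fixes the 3E geometry, which is kept through Zn transmetalation and Pd-catalysed coupling, and C6 is untouched.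

Step 3
Reactants: 8 (3R,5E)-1-(trimethylsilyl)-8-(triisopropylsilyl)oct-5-ene-1,7-diyn-3-ol
Product: 10 (2S,3R,5R)-2-[(triisopropylsilyl)ethynyl]-5-[(trimethylsilyl)ethynyl]oxolan-3-ol, via epoxy alcohol 9 (not isolated)
Conditions: D-fructose-derived Shi ketone (30 mol%), KHSO5 (as 2KHSO5·KHSO4·K2SO4), K2CO3, Bu4NHSO4 (4 mol%), MeCN/CH2(OMe)2/aq. Na2B4O7 buffer, 0 °C; extract and dry; CSA (10 mol%), 4 Å MS, CH2Cl2, 0 °C
Reagents that add atoms: potassium peroxymonosulfate [K+].[O-]S(=O)(=O)OO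
Why: Shi asymmetric epoxidation (chiral dioxirane, spiro transition state) delivers oxygen to one face of the only alkene to give the (3R,4R)-alkynyl epoxide under reagent control, and acid then triggers the 5-endo epoxide opening usual for 3,4-epoxy alcohols, O6 attacking the activated propargylic C3 with inversion (C3 S) and leaving the C4 hydroxyl (R) cis to the C6 side chain.

Step 4
Reactants: 10 (2S,3R,5R)-2-[(triisopropylsilyl)ethynyl]-5-[(trimethylsilyl)ethynyl]oxolan-3-ol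
Product: 11 (2S,3R,5R)-5-ethynyl-2-[(triisopropylsilyl)ethynyl]oxolan-3-ol
Conditions: K2CO3 (0.2 equiv), MeOH, 0 °C
Reagents that add atoms: none
Why: Base-catalysed methanolytic protodesilylation removes the unhindered C–SiMe3 group while the bulky C–Si(iPr)3 group and all three stereocentres stay intact.

Step 5
Reactants: 12 pent-4-yn-1-ol
Product: 14 (E)-5-iodopent-4-en-1-ol, via alkenylzirconocene 13 (not isolated)
Conditions: Cp2Zr(H)Cl (2.1 equiv), THF, rt; I2 (1.05 equiv), 0 °C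
Reagents that add atoms: iodine [I][I]
Why: Hydrozirconation–iodinolysis, in which syn Zr–H addition and stereoretentive Zr/I exchange give only the E vinyl iodide (no stereocentre is formed).

Step 6
Reactants: 14 (E)-5-iodopent-4-en-1-ol
Product: 15 (E)-5-iodopent-4-enal
Conditions: TEMPO (10 mol%), PhI(OAc)2 (1.1 equiv), CH2Cl2, rt
Reagents that add atoms: none
Why: Oxoammonium (TEMPO) oxidation stops at the aldehyde and does not touch the vinyl iodide.

Step 7
Reactants: 15 (E)-5-iodopent-4-enal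
Product: 18 (3R,4S,6E)-4-bromo-7-iodohept-6-en-3-ol, via alpha-bromoaldehyde 16 (not isolated), via magnesium alkoxide 17 (not isolated)
Conditions: (S)-2-{bis[3,5-bis(trifluoromethyl)phenyl](trimethylsilyloxy)methyl}pyrrolidine (10 mol%), PhCO2H (10 mol%), 4,4-dibromo-2,6-di-tert-butylcyclohexa-2,5-dien-1-one (1.0 equiv), CH2Cl2/pentane, −40 °C; cold solution cannulated into EtMgBr (2.5 equiv), Et2O, −78 °C; pH 7 buffer quench
Reagents that add atoms: 4,4-dibromo-2,6-di-tert-butylcyclohexa-2,5-dien-1-one CC(C)(C)C1=CC(Br)(Br)C=C(C(C)(C)C)C1=O; ethylmagnesium bromide CC[Mg]Br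
Why: Enamine-catalysed asymmetric α-bromination (the diarylprolinol silyl ether shields one face of the E-enamine) sets C12 (S) as the first stereocentre of this fragment, and immediate Grignard addition to the configurationally fragile α-bromoaldehyde follows the Cornforth model to give the 1,2-anti bromohydrin (C13 R).

Step 8
Reactants: 11 (2S,3R,5R)-5-ethynyl-2-[(triisopropylsilyl)ethynyl]oxolan-3-ol; 18 (3R,4S,6E)-4-bromo-7-iodohept-6-en-3-ol
Product: 19 (3R,4S,6E)-4-bromo-9-{(2R,4R,5S)-4-hydroxy-5-[(triisopropylsilyl)ethynyl]oxolan-2-yl}non-6-en-8-yn-3-ol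
Conditions: PdCl2(PPh3)2 (3 mol%), CuI (6 mol%), Et3N (3 equiv), THF, rt
Reagents that add atoms: none
Why: Sonogashira coupling joins C8 to C9 with retention of the E vinyl geometry under amine conditions too mild to close the bromohydrin to an epoxide or to insert into the secondary C–Br bond.

Step 9
Reactants: 19 (3R,4S,6E)-4-bromo-9-{(2R,4R,5S)-4-hydroxy-5-[(triisopropylsilyl)ethynyl]oxolan-2-yl}non-6-en-8-yn-3-ol
Product: 20 (3R,4S,6E,8Z)-4-bromo-9-{(2R,4R,5S)-4-hydroxy-5-[(triisopropylsilyl)ethynyl]oxolan-2-yl}nona-6,8-dien-3-ol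
Conditions: H2 (1 atm), Pd/CaCO3 poisoned with Pb(OAc)2, quinoline, EtOAc, 0 °C, stopped at one equivalent of H2
Reagents that add atoms: none
Why: Poisoned-palladium semihydrogenation adds H2 syn to the internal alkyne to give the 7Z alkene, while the triisopropylsilyl-shielded alkyne, the 9E alkene and the C–Br bond react much more slowly.

Step 10
Reactants: 20 (3R,4S,6E,8Z)-4-bromo-9-{(2R,4R,5S)-4-hydroxy-5-[(triisopropylsilyl)ethynyl]oxolan-2-yl}nona-6,8-dien-3-ol
Product: 22 (1R,3S,4R,6S)-3-{(R)-bromo[(2R,3R,5S,6R)-3,5-dibromo-6-ethyloxan-2-yl]methyl}-6-[(triisopropylsilyl)ethynyl]-2,5-dioxabicyclo[2.2.1]heptane, via monocyclised dibromo-oxane 21 (not isolated)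
Conditions: Ph3P=S (10 mol%), 4 Å MS, CH2Cl2, dark; NBS (1.1 equiv), −40 °C; then NBS (1.2 equiv), 0 °C to rt
Reagents that add atoms: N-bromosuccinimide O=C1CCC(=O)N1Br
Why: Proposed new method: a one-pot, two-directional double bromoetherification of a conjugated (Z,E)-diene flanked by two hydroxyls, not yet shown on such a diene, in which Lewis-base-activated NBS first brominates the more electron-rich, less hindered 9E alkene at C10, the allylic cation character at C9 (the vinyl group acting as the aryl group does in 6-endo halocyclisations of 5-aryl-4-pentenols) steers O13 to C9 through an all-equatorial chair so that C12/C13 fix C9 (S) and C10 (R) by anti addition to give 21, and the second equivalent then attacks the remaining 7Z alkene on the face anti to C10 (H9 inside to relieve allylic strain) while O4, held cis on ring A, opens the bromonium at C7 in 5-exo mode with the ring oxygen rather than the CH2 in the inside position, giving anti addition (7S,8R) and the endo side chain; the closest known reactions are Lewis-base-catalysed 5-exo and aryl-directed 6-endo bromoetherifications of 4-alkenols.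

Step 11
Reactants: 22 (1R,3S,4R,6S)-3-{(R)-bromo[(2R,3R,5S,6R)-3,5-dibromo-6-ethyloxan-2-yl]methyl}-6-[(triisopropylsilyl)ethynyl]-2,5-dioxabicyclo[2.2.1]heptane
Product: 23 (1R,3S,4R,6S)-3-{(R)-bromo[(2R,3R,5S,6R)-3,5-dibromo-6-ethyloxan-2-yl]methyl}-6-ethynyl-2,5-dioxabicyclo[2.2.1]heptane
Conditions: Bu4NF (1.2 equiv), AcOH (1.2 equiv), THF, 0 °C
Reagents that add atoms: none
Why: Fluoride-induced protodesilylation of the alkynylsilane, buffered with acetic acid so that the three secondary bromides are not eliminated, frees the terminal alkyne without touching any stereocentre.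

**Compound list** (cyclopentadienyl ligands are drawn σ-bonded in the SMILES)
1 | 3-(trimethylsilyl)prop-2-ynal | C[Si](C)(C)C#CC=O | starting material
2 | allenylboronic acid pinacol ester | C=C=CB1OC(C)(C)C(C)(C)O1 | starting material
3 | pinacol borate ester of 4 | C[Si](C)(C)C#C[C@H](OB1OC(C)(C)C(C)(C)O1)CC#C | intermediate
4 | (3R)-1-(trimethylsilyl)hexa-1,5-diyn-3-ol | C[Si](C)(C)C#C[C@H](O)CC#C | intermediate
5 | (bromoethynyl)triisopropylsilane | CC(C)[Si](C#CBr)(C(C)C)C(C)C | starting material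
6 | (E)-alkenylzirconocene chloride of 4 (O–ZrCp2Cl alkoxide) | C[Si](C)(C)C#C[C@H](O[Zr](Cl)(C1C=CC=C1)C1C=CC=C1)C/C=C/[Zr](Cl)(C1C=CC=C1)C1C=CC=C1 | intermediate
7 | (E)-alkenylzinc chloride of 4 (O–ZrCp2Cl alkoxide) | C[Si](C)(C)C#C[C@H](O[Zr](Cl)(C1C=CC=C1)C1C=CC=C1)C/C=C/[Zn]Cl | intermediate
8 | (3R,5E)-1-(trimethylsilyl)-8-(triisopropylsilyl)oct-5-ene-1,7-diyn-3-ol | C[Si](C)(C)C#C[C@H](O)C/C=C/C#C[Si](C(C)C)(C(C)C)C(C)C | intermediate
9 | (2R)-1-{(2R,3R)-3-[(triisopropylsilyl)ethynyl]oxiran-2-yl}-4-(trimethylsilyl)but-3-yn-2-ol | C[Si](C)(C)C#C[C@H](O)C[C@H]1O[C@@H]1C#C[Si](C(C)C)(C(C)C)C(C)C | intermediate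
10 | (2S,3R,5R)-2-[(triisopropylsilyl)ethynyl]-5-[(trimethylsilyl)ethynyl]oxolan-3-ol | C[Si](C)(C)C#C[C@H]1C[C@@H](O)[C@@H](O1)C#C[Si](C(C)C)(C(C)C)C(C)C | intermediate
11 | (2S,3R,5R)-5-ethynyl-2-[(triisopropylsilyl)ethynyl]oxolan-3-ol | C#C[C@H]1C[C@@H](O)[C@@H](O1)C#C[Si](C(C)C)(C(C)C)C(C)C | intermediate
12 | pent-4-yn-1-ol | C#CCCCO | starting material
13 | (E)-alkenylzirconocene chloride of 12 (O–ZrCp2Cl alkoxide) | Cl[Zr](OCCC/C=C/[Zr](Cl)(C1C=CC=C1)C1C=CC=C1)(C1C=CC=C1)C1C=CC=C1 | intermediate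
14 | (E)-5-iodopent-4-en-1-ol | OCCC/C=C/I | intermediate
15 | (E)-5-iodopent-4-enal | O=CCC/C=C/I | intermediate
16 | (2S,4E)-2-bromo-5-iodopent-4-enal | O=C[C@@H](Br)C/C=C/I | intermediate
17 | bromomagnesium alkoxide of 18 | CC[C@@H](O[Mg]Br)[C@@H](Br)C/C=C/I | intermediate
18 | (3R,4S,6E)-4-bromo-7-iodohept-6-en-3-ol | CC[C@@H](O)[C@@H](Br)C/C=C/I | intermediate
19 | (3R,4S,6E)-4-bromo-9-{(2R,4R,5S)-4-hydroxy-5-[(triisopropylsilyl)ethynyl]oxolan-2-yl}non-6-en-8-yn-3-ol | CC[C@@H](O)[C@@H](Br)C/C=C/C#C[C@H]1C[C@@H](O)[C@@H](O1)C#C[Si](C(C)C)(C(C)C)C(C)C | intermediate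
20 | (3R,4S,6E,8Z)-4-bromo-9-{(2R,4R,5S)-4-hydroxy-5-[(triisopropylsilyl)ethynyl]oxolan-2-yl}nona-6,8-dien-3-ol | CC[C@@H](O)[C@@H](Br)C/C=C/C=C\[C@H]1C[C@@H](O)[C@@H](O1)C#C[Si](C(C)C)(C(C)C)C(C)C | intermediate
21 | (2S,3R,5R)-5-{(Z)-2-[(2S,3R,5S,6R)-3,5-dibromo-6-ethyloxan-2-yl]ethenyl}-2-[(triisopropylsilyl)ethynyl]oxolan-3-ol | CC(C)[Si](C(C)C)(C(C)C)C#C[C@@H]1O[C@H](C[C@H]1O)/C=C\[C@@H]2O[C@H](CC)[C@@H](Br)C[C@H]2Br | intermediate
22 | (1R,3S,4R,6S)-3-{(R)-bromo[(2R,3R,5S,6R)-3,5-dibromo-6-ethyloxan-2-yl]methyl}-6-[(triisopropylsilyl)ethynyl]-2,5-dioxabicyclo[2.2.1]heptane | CC(C)[Si](C(C)C)(C(C)C)C#C[C@@H]1O[C@@H]2C[C@H]1O[C@@H]2[C@@H](Br)[C@@H]1O[C@H](CC)[C@@H](Br)C[C@H]1Br | intermediate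
23 | (1R,3S,4R,6S)-3-{(R)-bromo[(2R,3R,5S,6R)-3,5-dibromo-6-ethyloxan-2-yl]methyl}-6-ethynyl-2,5-dioxabicyclo[2.2.1]heptane, (3S,4R,6R,7S,8R,9R,10R,12S,13R) in chain numbering | C#C[C@@H]1O[C@@H]2C[C@H]1O[C@@H]2[C@@H](Br)[C@@H]1O[C@H](CC)[C@@H](Br)C[C@H]1Br | target

**Step count.** There are 11 steps in total, with each telescoped operation counted as one step. The longest linear sequence is 8 steps (steps 1, 2, 3, 4, 8, 9, 10, 11).

**Steps most likely to fail**

Step 10 (the proposed new step).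
- The first closure could go 5-exo or by 1,4-addition across the diene.
- The second closure could go 6-endo to a dioxabicyclo[3.2.1]octane, or could occur on the wrong alkene face.
- The fallback uses known reactions only. It sets out from 11 and 18 and comes back at 22.
- Pd-catalysed syn-hydrostannation of 11 (Bu3SnH, PdCl2(PPh3)2, THF, 0 °C) gives (2S,3R,5R)-5-[(E)-2-(tributylstannyl)ethenyl]-2-[(triisopropylsilyl)ethynyl]oxolan-3-ol F1.
- Base-free coupling with 18 mediated by copper thiophene-2-carboxylate (NMP, 0 °C) gives (3R,4S,6E,8E)-4-bromo-9-{(2R,4R,5S)-4-hydroxy-5-[(triisopropylsilyl)ethynyl]oxolan-2-yl}nona-6,8-dien-3-ol F2.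
- One equivalent of NBS closes ring C alone, in a single π-donor-directed 6-endo bromoetherification. This gives (2S,3R,5R)-5-{(E)-2-[(2S,3R,5S,6R)-3,5-dibromo-6-ethyloxan-2-yl]ethenyl}-2-[(triisopropylsilyl)ethynyl]oxolan-3-ol F3.
- Shi epoxidation of the now E-configured C7=C8 alkene with the same ketone gives (2S,3R,5R)-5-{(2R,3S)-3-[(2S,3R,5S,6R)-3,5-dibromo-6-ethyloxan-2-yl]oxiran-2-yl}-2-[(triisopropylsilyl)ethynyl]oxolan-3-ol F4.
- CSA-catalysed 5-exo epoxide opening by O4 at C7, with inversion, closes ring B stereospecifically. This gives (S)-[(2S,3R,5S,6R)-3,5-dibromo-6-ethyloxan-2-yl]{(1R,3R,4R,6S)-6-[(triisopropylsilyl)ethynyl]-2,5-dioxabicyclo[2.2.1]heptan-3-yl}methanol F5.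
- Appel-type bromination with inversion at C8 (CBr4, P(n-C8H17)3, toluene, 70 °C) gives 22.

Step 9.
- The diene could be over-reduced, or the silyl alkyne could be partly reduced.
- The fallback sets out from 11 and 18 and comes back at 20.
- Et3B/air-initiated radical hydrostannation of 11 (Bu3SnH, toluene, −78 °C, kinetic Z selectivity) gives (2S,3R,5R)-5-[(Z)-2-(tributylstannyl)ethenyl]-2-[(triisopropylsilyl)ethynyl]oxolan-3-ol F6.
- F6 is coupled with 18 by copper thiophene-2-carboxylate with retention of both alkene geometries. This gives 20 directly, so neither 19 nor a hydrogenation is needed.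

Step 7.
- The amine catalyst could racemise 16, and the anti selectivity of the Grignard addition may be modest.
- The fallback sets out from 14 and comes back at 16.
- Compound 14 is oxidised (TEMPO, PhI(OAc)2, MeCN/H2O) to (E)-5-iodopent-4-enoic acid F7.
- F7 is converted with (COCl)2 and catalytic DMF into (E)-5-iodopent-4-enoyl chloride F8.
- A cinchona-alkaloid-catalysed ketene α-bromination follows. It uses benzoylquinine or its pseudo-enantiomer, 2,4,4,6-tetrabromocyclohexa-2,5-dien-1-one, iPr2NEt, toluene, −78 °C. It gives the configurationally stable 2,4,6-tribromophenyl (2S,4E)-2-bromo-5-iodopent-4-enoate F9.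
- iBu2AlH at −78 °C then releases 16 with no amine present, and EtMgBr is added to the same flask as in step 7.

**Further compounds**
F1 | step 10 | (2S,3R,5R)-5-[(E)-2-(tributylstannyl)ethenyl]-2-[(triisopropylsilyl)ethynyl]oxolan-3-ol | CCCC[Sn](CCCC)(CCCC)/C=C/[C@H]1C[C@@H](O)[C@@H](O1)C#C[Si](C(C)C)(C(C)C)C(C)C
F2 | step 10 | (3R,4S,6E,8E)-4-bromo-9-{(2R,4R,5S)-4-hydroxy-5-[(triisopropylsilyl)ethynyl]oxolan-2-yl}nona-6,8-dien-3-ol | CC[C@@H](O)[C@@H](Br)C/C=C/C=C/[C@H]1C[C@@H](O)[C@@H](O1)C#C[Si](C(C)C)(C(C)C)C(C)C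
F3 | step 10 | (2S,3R,5R)-5-{(E)-2-[(2S,3R,5S,6R)-3,5-dibromo-6-ethyloxan-2-yl]ethenyl}-2-[(triisopropylsilyl)ethynyl]oxolan-3-ol | CC(C)[Si](C(C)C)(C(C)C)C#C[C@@H]1O[C@H](C[C@H]1O)/C=C/[C@@H]2O[C@H](CC)[C@@H](Br)C[C@H]2Br
F4 | step 10 | (2S,3R,5R)-5-{(2R,3S)-3-[(2S,3R,5S,6R)-3,5-dibromo-6-ethyloxan-2-yl]oxiran-2-yl}-2-[(triisopropylsilyl)ethynyl]oxolan-3-ol | CC(C)[Si](C(C)C)(C(C)C)C#C[C@@H]1O[C@H](C[C@H]1O)[C@H]3O[C@@H]3[C@@H]2O[C@H](CC)[C@@H](Br)C[C@H]2Br
F5 | step 10 | (S)-[(2S,3R,5S,6R)-3,5-dibromo-6-ethyloxan-2-yl]{(1R,3R,4R,6S)-6-[(triisopropylsilyl)ethynyl]-2,5-dioxabicyclo[2.2.1]heptan-3-yl}methanol | CC(C)[Si](C(C)C)(C(C)C)C#C[C@@H]1O[C@@H]2C[C@H]1O[C@@H]2[C@H](O)[C@@H]1O[C@H](CC)[C@@H](Br)C[C@H]1Br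
F6 | step 9 | (2S,3R,5R)-5-[(Z)-2-(tributylstannyl)ethenyl]-2-[(triisopropylsilyl)ethynyl]oxolan-3-ol | CCCC[Sn](CCCC)(CCCC)/C=C\[C@H]1C[C@@H](O)[C@@H](O1)C#C[Si](C(C)C)(C(C)C)C(C)C
F7 | step 7 | (E)-5-iodopent-4-enoic acid | OC(=O)CC/C=C/I
F8 | step 7 | (E)-5-iodopent-4-enoyl chloride | ClC(=O)CC/C=C/I
F9 | step 7 | 2,4,6-tribromophenyl (2S,4E)-2-bromo-5-iodopent-4-enoate | O=C(Oc1c(Br)cc(Br)cc1Br)[C@@H](Br)C/C=C/I
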